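At the last reading of the ochre flask, 90.0 s, Z stood to X as 0.639; I called this, Z divided by X at one moment, the standing ratio and ran the flask on it.

| flask | X | D | temperature | remark | time |
|---|---|---|---|---|---|
| ochre | 0.10 M | 0.5 mol% | 5 °C | the very flask that is asked about, followed so far |  |
| red | 0.10 M | 1 mol% | 0 °C | run made earlier |  |
| flask | 0.10 M | 0.5 mol% | 5 °C |  | 2.5 min |

ochre run (percent of the X charged)

| time / s | Z / % | X / % |
|---|---|---|
| 12.0 | 22.9 | 72.3 |
| 30.0 | 27.3 | 58.5 |
| 60.0 | 23.0 | 43.5 |
| 90.0 | 23.4 | 36.6 |

red run (percent of the X charged)

| time / min | Z / % | X / % |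
|---|---|---|
| 0.200 | 30.7 | 61.7 |
| 0.500 | 27.2 | 41.4 |
| 1.00 | 24.7 | 31.5 |
| 2.50 | 17.6 | 19.2 |

(each reading ± 1 percentage point)

- Friday's: change nothing and wait 5.0 min more
- Sunday's: at 2.5 min raise the temperature by 10 K, then wait 5.0 min
- Thursday's: at 2.5 min take out 90 % of the Z then present, then wait 5.0 min
- Saturday's: at 2.5 min add D, 100 % of the amount charged, then wait 5.0 min

- Z that was removed still counts
- additions bring no volume worth counting

- Z, in percent of the X first charged, at 2.5 min
- what to do for the largest gain in Z; "none" if nothing gains more than 2 percentage points (Friday's / Sunday's / Thursday's / Saturday's / none)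
- Z present, with what was taken out counted in, in percent of the X first charged, after Friday's
- Z present, with what was taken out counted in, in percent of the X first charged, after Thursday's

The curve of Z in the ochre flask began steeply: by 12.0 s it held 22.9 %, a fraction 0.827 of the X already lost. The knee followed, with the highest reading, 27.3 %, at 30.0 s. After that Z read 23.0 % and 23.4 % while X kept falling, and the ratio read 0.529, then 0.639, each with the scatter of its two readings. The red run, which differed from the ochre flask in both D and temperature, ended at 0.917, so I kept the ochre ratio for the ochre flask.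

X and Z together, the pool, fell from 66.5 % to 60.0 % in 30.0 s. At that same factor per interval, I put the ochre pool at 48.8 % at 2.5 min. Z takes a share 0.390 of the pool, so I landed at 19.0 %. On this reckoning Z has no level of its own and sinks with the pool, so waiting loses. For Thursday's I reckoned 17.1 % banked and the remaining pool split again by the same share, a total of 29.5 % before further drain.

The forecast gave 20.5 %, 15 % for Friday's and 26 % for Thursday's, and chose Thursday's, holding of the other moves that “More D or heat only pushes further along the same declining curve.” My Z stood lower than its figure, and my Thursday's total higher.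

The flask gave 19.8 %, 14.7 % after Friday's and 29.7 % after Thursday's, and Thursday's gained 9.8 percentage points.

    X + D ⇌ Z + D, rate k1*[X]*[D] forward; the back reaction follows from the equilibrium constant (K = 0.660, k = 75.0 /M/s, Ea = 37.0 kJ/mol, ΔH = −48.0 kJ/mol)
    Z + D ⇌ J + D, rate k2*[D]*[Z] forward; the back reaction follows from the equilibrium constant (K = 2.30, k = 60.0 /M/s, Ea = 39.0 kJ/mol, ΔH = −40.0 kJ/mol)
    J + D ⇌ L + D, rate k3*[D]*[J] forward; the back reaction follows from the equilibrium constant (K = 2.20, k = 5.40 /M/s, Ea = 51.0 kJ/mol, ΔH = 19.0 kJ/mol)
    (constants at 5 °C)

Besides X and Z, the flask held J at 38.0 % and L at 10.3 % at 2.5 min. Z still stood by X: the standing ratio times the 32 % of X left gives 20.4 %. In the same flask read at 10 min, L held the most, 36.8 %, and the ratio times X at 20.6 % gives 13.2 %, where Z stood at 13.4 %.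

(The data come from a simulation for substances that don't exist, noise included.)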